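**Retrosynthetic overview** (rings lettered A–E from the 2,4,6-trihydroxyphenyl end to the 3,4,5-trihydroxyphenyl end)
1. Target ⇐ 13-fold O-demethylation of its trideca-O-methyl ether; all five benzene rings are bought pre-formed and no ring is built.
2. Last C–O bond (ring C–O–ring B): oxidative copper coupling of a ring E–D–C arylboronate with a ring B–A phenol.
3. E–D–C boronate ⇐ sterically controlled C–H borylation of ring C ⇐ Ullmann C–O coupling (ring D–O–ring C) of the E–D phenol with 2-iodo-1,3-dimethoxybenzene.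
4. E–D phenol ⇐ dehydrogenative ortho C–O dimerisation of 3,4,5-trimethoxyphenol (ring E–O–ring D, new step).
5. B–A phenol ⇐ Dakin oxidation ⇐ Ullmann C–O coupling (ring B–O–ring A) of 2,4,6-trimethoxyphenol with 2-bromo-4,6-dimethoxybenzaldehyde. Order of joining: E–D, D–C, separately B–A, then C–B.

Assumption: the target has no stereocentre and its diaryl ether axes rotate freely, so it is achiral and no stereocontrol is needed; the phenols, the aryl iodide and the bromoaldehydes named as starting materials are taken as purchasable.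

**Route**

Step 1
Reactants: 1 3,4,5-trimethoxyphenol (two molecules)
Product: 3 3,4,5-trimethoxy-2-(3,4,5-trimethoxyphenoxy)phenol, via bis(aryloxy)iodane 2 (not isolated)
Conditions: PhIO (0.5 equiv, added in portions), 4 Å MS, CH2Cl2, −30 °C → 23 °C
Reagents that add atoms: none
Why: Proposed new method: iodane-templated dehydrogenative ortho C–O homocoupling, in which PhIO condenses with two molecules of 1 to the trivalent iodine species 2 and one aryloxy oxygen is then delivered through a five-membered transition state to the ortho carbon of the other aryloxy ligand as PhI leaves, followed by rearomatising proton shift; the para carbon is out of reach and already carries OMe, and C–C coupling would need a tetra-ortho-oxygenated biaryl, so O–C(ortho) coupling should dominate; closest known reaction type: ligand coupling and iodonio-Claisen ortho functionalisation at trivalent iodine, and PhI(OAc)2-mediated oxidative phenol coupling.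

Step 2
Reactants: 3 3,4,5-trimethoxy-2-(3,4,5-trimethoxyphenoxy)phenol, 4 2-iodo-1,3-dimethoxybenzene (1.5 equiv)
Product: 5 1-(2,6-dimethoxyphenoxy)-3,4,5-trimethoxy-2-(3,4,5-trimethoxyphenoxy)benzene
Conditions: CuI (10 mol%), picolinic acid (20 mol%), K3PO4 (2 equiv), DMSO, 90 °C, Ar
Reagents that add atoms: none
Why: Ullmann-type copper-catalysed O-arylation with the picolinic acid ligand system that tolerates ortho-substituted phenols and ortho-substituted aryl iodides; 3 has only one free OH and nothing else in either partner reacts.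

Step 3
Reactants: 5 1-(2,6-dimethoxyphenoxy)-3,4,5-trimethoxy-2-(3,4,5-trimethoxyphenoxy)benzene
Product: 6 2-{3,5-dimethoxy-4-[3,4,5-trimethoxy-2-(3,4,5-trimethoxyphenoxy)phenoxy]phenyl}-4,4,5,5-tetramethyl-1,3,2-dioxaborolane
Conditions: [Ir(OMe)(cod)]2 (1.5 mol%), 4,4′-di-tert-butyl-2,2′-bipyridine (3 mol%), B2pin2 (1.0 equiv), THF, 80 °C
Reagents that add atoms: bis(pinacolato)diboron, CC1(C)OB(OC1(C)C)B1OC(C)(C)C(C)(C)O1
Why: Iridium-catalysed C–H borylation is sterically controlled, and the C–H para to the aryloxy oxygen of ring C is the only aromatic C–H in 5 with no ortho substituent (every other ring hydrogen sits next to at least one oxygen substituent), so boron goes exactly where electrophilic substitution would not.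

Step 4
Reactants: 7 2,4,6-trimethoxyphenol, 8 2-bromo-4,6-dimethoxybenzaldehyde
Product: 9 2,4-dimethoxy-6-(2,4,6-trimethoxyphenoxy)benzaldehyde
Conditions: CuI (10 mol%), N,N-dimethylglycine hydrochloride (30 mol%), Cs2CO3 (2.5 equiv), 1,4-dioxane, 100 °C, Ar
Reagents that add atoms: none
Why: Ullmann-type O-arylation in which the ortho-formyl group activates the C–Br bond and the hindered, electron-rich phenol is the nucleophile; the non-enolisable aldehyde survives carbonate base.

Step 5
Reactants: 9 2,4-dimethoxy-6-(2,4,6-trimethoxyphenoxy)benzaldehyde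
Product: 11 2,4-dimethoxy-6-(2,4,6-trimethoxyphenoxy)phenol, via aryl formate 10 (not isolated)
Conditions: 35% aq. H2O2 (1.5 equiv), H2SO4 (cat.), MeOH, 23 °C
Reagents that add atoms: hydrogen peroxide, OO
Why: Dakin oxidation (Baeyer–Villiger-type aryl migration, strongly favoured for a 2,4,6-trioxygenated aryl group) gives formate 10, which acidic methanol cleaves in the same flask to the phenol.

Step 6
Reactants: 6 the ring E–D–C pinacol boronate (1.5 equiv), 11 2,4-dimethoxy-6-(2,4,6-trimethoxyphenoxy)phenol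
Product: 12 1-{2,6-dimethoxy-4-[2,4-dimethoxy-6-(2,4,6-trimethoxyphenoxy)phenoxy]phenoxy}-3,4,5-trimethoxy-2-(3,4,5-trimethoxyphenoxy)benzene (the trideca-O-methyl ether of the target)
Conditions: Cu(OAc)2 (2.0 equiv), pyridine (6 equiv), 4 Å MS, MeCN, dry air, 50 °C
Reagents that add atoms: none
Why: Chan–Lam oxidative C–O coupling puts the hindered partner on the phenol side and the unhindered, electron-rich aryl group on boron, which is the favourable polarity; no halide or free OH elsewhere competes.

Step 7
Reactants: 12 the trideca-O-methyl ether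
Product: 13 2-{2-[3,5-dihydroxy-4-[3,4,5-trihydroxy-2-(3,4,5-trihydroxyphenoxy)phenoxy]phenoxy]-3,5-dihydroxyphenoxy}benzene-1,3,5-triol (CNP0243665.0)
Conditions: BBr3 (26 equiv), CH2Cl2, −78 °C → 23 °C, 24 h; then MeOH, degassed H2O, Ar
Reagents that add atoms: none
Why: Lewis-acid ether cleavage in which bromide attacks the methyl carbon of each ArO(Me)–boron adduct (SN2), while the four aryl–O–aryl bonds have no sp3 carbon to attack and survive; hydrolysis of the aryl borates releases the 13 hydroxyls.

**Compound list**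
1 | 3,4,5-trimethoxyphenol | COc1cc(O)cc(OC)c1OC | starting material
2 | phenylbis(3,4,5-trimethoxyphenoxy)-λ3-iodane | COc1cc(OI(Oc2cc(OC)c(OC)c(OC)c2)c2ccccc2)cc(OC)c1OC | intermediate (not isolated)
3 | 3,4,5-trimethoxy-2-(3,4,5-trimethoxyphenoxy)phenol | COc1cc(Oc2c(O)cc(OC)c(OC)c2OC)cc(OC)c1OC | intermediate
4 | 2-iodo-1,3-dimethoxybenzene | COc1cccc(OC)c1I | starting material
5 | 1-(2,6-dimethoxyphenoxy)-3,4,5-trimethoxy-2-(3,4,5-trimethoxyphenoxy)benzene | COc1cc(Oc2c(Oc3c(OC)cccc3OC)cc(OC)c(OC)c2OC)cc(OC)c1OC | intermediate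
6 | 2-{3,5-dimethoxy-4-[3,4,5-trimethoxy-2-(3,4,5-trimethoxyphenoxy)phenoxy]phenyl}-4,4,5,5-tetramethyl-1,3,2-dioxaborolane | COc1cc(Oc2c(Oc3c(OC)cc(B4OC(C)(C)C(C)(C)O4)cc3OC)cc(OC)c(OC)c2OC)cc(OC)c1OC | intermediate
7 | 2,4,6-trimethoxyphenol | COc1cc(OC)c(O)c(OC)c1 | starting material
8 | 2-bromo-4,6-dimethoxybenzaldehyde | COc1cc(Br)c(C=O)c(OC)c1 | starting material
9 | 2,4-dimethoxy-6-(2,4,6-trimethoxyphenoxy)benzaldehyde | COc1cc(OC)c(Oc2cc(OC)cc(OC)c2C=O)c(OC)c1 | intermediate
10 | 2,4-dimethoxy-6-(2,4,6-trimethoxyphenoxy)phenyl formate | COc1cc(OC)c(Oc2cc(OC)cc(OC)c2OC=O)c(OC)c1 | intermediate (not isolated)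
11 | 2,4-dimethoxy-6-(2,4,6-trimethoxyphenoxy)phenol | COc1cc(OC)c(Oc2cc(OC)cc(OC)c2O)c(OC)c1 | intermediate
12 | 1-{2,6-dimethoxy-4-[2,4-dimethoxy-6-(2,4,6-trimethoxyphenoxy)phenoxy]phenoxy}-3,4,5-trimethoxy-2-(3,4,5-trimethoxyphenoxy)benzene | COc1cc(Oc2c(Oc3c(OC)cc(Oc4c(Oc5c(OC)cc(OC)cc5OC)cc(OC)cc4OC)cc3OC)cc(OC)c(OC)c2OC)cc(OC)c1OC | intermediate
13 | 2-{2-[3,5-dihydroxy-4-[3,4,5-trihydroxy-2-(3,4,5-trihydroxyphenoxy)phenoxy]phenoxy]-3,5-dihydroxyphenoxy}benzene-1,3,5-triol | Oc1cc(O)c(Oc2cc(O)cc(O)c2Oc2cc(O)c(Oc3cc(O)c(O)c(O)c3Oc3cc(O)c(O)c(O)c3)c(O)c2)c(O)c1 | target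

**Step count:** 7 steps in total. Longest linear sequence: 5 steps (1 → 2 → 3 → 6 → 7); steps 4 and 5 form the side branch.

**Three steps most likely to fail**

Step 1 (the proposed new step). The iodane may instead give 2,6-dimethoxy-1,4-benzoquinone (para attack, loss of methyl), C–C dimers, or over-oxidise 3. The fallback uses known chemistry, sets out from 1 and comes back at 3. Compound 1 is coupled with purchased 2-bromo-3,4,5-trimethoxybenzaldehyde (COc1cc(C=O)c(Br)c(OC)c1OC) under Ullmann conditions (CuI, N,N-dimethylglycine hydrochloride, Cs2CO3, 1,4-dioxane, 100 °C) to give 3,4,5-trimethoxy-2-(3,4,5-trimethoxyphenoxy)benzaldehyde F1. Dakin oxidation of this aldehyde (aq. H2O2, cat. H2SO4, MeOH) runs through 3,4,5-trimethoxy-2-(3,4,5-trimethoxyphenoxy)phenyl formate F2 and delivers 3. This costs one extra step.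

Step 6. The phenol 11 is di-ortho-substituted and easily oxidised, and pinacol boronates react sluggishly with divalent copper, so protodeboronation of 6 or quinone formation from 11 may win. The fallback sets out from 6 and comes back at 12, replacing the oxidative boron coupling by a non-oxidative aryl halide coupling. Bromodeboronation of 6 (CuBr2, MeOH/H2O, 80 °C) gives 1-(4-bromo-2,6-dimethoxyphenoxy)-3,4,5-trimethoxy-2-(3,4,5-trimethoxyphenoxy)benzene F3. This unhindered bromide is then joined to 11 by Ullmann O-arylation under argon (CuI, N,N-dimethylglycine hydrochloride, Cs2CO3, 1,4-dioxane, 100 °C) to give 12.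

Step 7. Thirteen demethylations must all go to completion, and the free polyphenol (pyrogallol and hydroxyhydroquinone-type rings) oxidises readily in air, so the main risk is a partly methylated or degraded mixture that cannot be purified. The fallback sets out from 12 and comes back at 13 by a capture-and-release sequence. After BBr3 treatment and methanol quench the crude product is not isolated but acetylated directly (Ac2O, pyridine, cat. DMAP, 23 °C) to the trideca-O-acetate of 13 F4. This is stable, can be chromatographed on silica and separated from under-demethylated material. Acid methanolysis (HCl in degassed MeOH, 23 °C, Ar) then releases 13 with only volatile by-products.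

**Further compounds**
F1 | step 1 | 3,4,5-trimethoxy-2-(3,4,5-trimethoxyphenoxy)benzaldehyde | COc1cc(Oc2c(C=O)cc(OC)c(OC)c2OC)cc(OC)c1OC
F2 | step 1 | 3,4,5-trimethoxy-2-(3,4,5-trimethoxyphenoxy)phenyl formate | COc1cc(Oc2c(OC=O)cc(OC)c(OC)c2OC)cc(OC)c1OC
F3 | step 6 | 1-(4-bromo-2,6-dimethoxyphenoxy)-3,4,5-trimethoxy-2-(3,4,5-trimethoxyphenoxy)benzene | COc1cc(Oc2c(Oc3c(OC)cc(Br)cc3OC)cc(OC)c(OC)c2OC)cc(OC)c1OC
F4 | step 7 | trideca-O-acetate of 13 | CC(=O)Oc1cc(OC(C)=O)c(Oc2cc(OC(C)=O)cc(OC(C)=O)c2Oc2cc(OC(C)=O)c(Oc3cc(OC(C)=O)c(OC(C)=O)c(OC(C)=O)c3Oc3cc(OC(C)=O)c(OC(C)=O)c(OC(C)=O)c3)c(OC(C)=O)c2)c(OC(C)=O)c1
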